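**Retrosynthetic overview**
- Target 8 is a flavone, 2-(3-hydroxy-4,5-dimethoxyphenyl)-6,7,8-trimethoxychromen-4-one; it has no stereocentre.
- Ring C (the pyranone) is formed last, by oxidative cyclisation of 2'-hydroxychalcone 6 (O1–C2 bond and C2=C3 unsaturation).
- Chalcone 6 is cut at the enone C=C (Claisen–Schmidt) into acetophenone 3 (ring A) and aldehyde 4 (ring B).
- Acetophenone 3 comes from ortho-C-acylation of 2,3,4-trimethoxyphenol 1.
- Rings A and B are bought intact; only ring C is built, with no protecting groups.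

Assumption: the target is achiral, so the "single enantiomer" requirement is met trivially; compounds 1 and 4 are taken as catalogue materials.

**Step 1**
Reactants: 1 2,3,4-trimethoxyphenol
Product: 3 1-(2-hydroxy-3,4,5-trimethoxyphenyl)ethanone, via difluoroboron chelate 2 (not isolated)
Conditions: AcOH, BF3·OEt2 (3 equiv), 90 °C, 3 h; then H2O/EtOH, reflux, 30 min
Reagents that add atoms: acetic acid CC(=O)O
Why: BF3-promoted Friedel–Crafts (Fries-type) ortho-acylation places the acetyl group at C6, the only free position ortho to the phenol and para to the 3-OMe group; the ketone is held as the six-membered BF2 chelate 2, which water cleaves on work-up, and no stereocentre is formed.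

**Step 2**
Reactants: 3 1-(2-hydroxy-3,4,5-trimethoxyphenyl)ethanone; 4 3-hydroxy-4,5-dimethoxybenzaldehyde
Product: 6 (E)-1-(2-hydroxy-3,4,5-trimethoxyphenyl)-3-(3-hydroxy-4,5-dimethoxyphenyl)prop-2-en-1-one, via aldol adduct 5 (not isolated)
Conditions: KOH (50% aq., 12 equiv), EtOH, rt, 48 h; then aq. HCl to pH 3
Reagents that add atoms: none
Why: Claisen–Schmidt (crossed aldol) condensation, in which the enolate of 3 adds to the non-enolisable aldehyde 4 (its meta-phenoxide is not conjugated with the formyl group, so it stays electrophilic) and aldol 5 loses water by E1cB to the conjugated, thermodynamically preferred E-enone, leaving no stereocentre.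

**Step 3**
Reactants: 6 (E)-1-(2-hydroxy-3,4,5-trimethoxyphenyl)-3-(3-hydroxy-4,5-dimethoxyphenyl)prop-2-en-1-one
Product: 8 2-(3-hydroxy-4,5-dimethoxyphenyl)-6,7,8-trimethoxy-4H-chromen-4-one, via flavanone 7 (not isolated)
Conditions: I2 (10 mol%), DMSO, 130 °C, 3 h
Reagents that add atoms: none
Why: Iodine-catalysed oxidative cyclisation of a 2'-hydroxychalcone, in which intramolecular oxa-Michael addition closes ring C to flavanone 7 and the I2/DMSO couple dehydrogenates C2–C3 (DMSO is the terminal oxidant), so the C2 stereocentre of 7 is erased and the achiral flavone results.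

**Compound list**
1 | 2,3,4-trimethoxyphenol | COc1ccc(O)c(OC)c1OC | starting material
2 | 2,2-difluoro-6,7,8-trimethoxy-4-methyl-1,3,2-benzodioxaborinine (zwitterionic O–BF2–O=C chelate of ketone 3) | COc1cc2C(C)=[O+][B-](F)(F)Oc2c(OC)c1OC | intermediate
3 | 1-(2-hydroxy-3,4,5-trimethoxyphenyl)ethanone | CC(=O)c1cc(OC)c(OC)c(OC)c1O | intermediate
4 | 3-hydroxy-4,5-dimethoxybenzaldehyde | COc1cc(C=O)cc(O)c1OC | starting material
5 | 3-hydroxy-1-(2-hydroxy-3,4,5-trimethoxyphenyl)-3-(3-hydroxy-4,5-dimethoxyphenyl)propan-1-one (racemic aldol adduct) | COc1cc(C(O)CC(=O)c2cc(OC)c(OC)c(OC)c2O)cc(O)c1OC | intermediate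
6 | (E)-1-(2-hydroxy-3,4,5-trimethoxyphenyl)-3-(3-hydroxy-4,5-dimethoxyphenyl)prop-2-en-1-one | COc1cc(/C=C/C(=O)c2cc(OC)c(OC)c(OC)c2O)cc(O)c1OC | intermediate
7 | 2-(3-hydroxy-4,5-dimethoxyphenyl)-6,7,8-trimethoxychroman-4-one (racemic flavanone) | COc1cc(C2CC(=O)c3cc(OC)c(OC)c(OC)c3O2)cc(O)c1OC | intermediate
8 | 2-(3-hydroxy-4,5-dimethoxyphenyl)-6,7,8-trimethoxy-4H-chromen-4-one (3'-hydroxy-6,7,8,4',5'-pentamethoxyflavone, achiral) | COc1cc(-c2cc(=O)c3cc(OC)c(OC)c(OC)c3o2)cc(O)c1OC | target

**Total step count:** 3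
**Longest linear sequence:** 3 steps (1 → 3 → 6 → 8)

**Steps most likely to fail** (the route has three steps; all are listed in route order; step 2 is the riskiest, then step 3, then step 1)

Step 1. Risk: competing C-acylation at C5 (para to the 2-OMe group) or a sluggish reaction on the crowded, electron-rich phenol. The fallback sets out from 1 and comes back at 3, using a phenoxide-directed route that can only functionalise the position ortho to oxygen. Compound 1 is formylated with MgCl2, Et3N and paraformaldehyde in MeCN at reflux to give 2-hydroxy-3,4,5-trimethoxybenzaldehyde F1. Addition of MeMgBr (2.5 equiv, THF, 0 °C) gives racemic 1-(2-hydroxy-3,4,5-trimethoxyphenyl)ethanol F2. Oxidation of this benzylic alcohol with MnO2 in CH2Cl2 at rt delivers 3.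

Step 2. Risk: the phenoxide form of 4 is a weaker, poorly soluble electrophile, and the polyanionic mixture may stall or give chalcone/flavanone mixtures. The fallback sets out from 4 and comes back at 6, masking the phenol so that a neutral aldehyde is condensed. Compound 4 is treated with MOMCl and iPr2NEt in CH2Cl2 to give 3,4-dimethoxy-5-(methoxymethoxy)benzaldehyde F3. Claisen–Schmidt condensation of this with 3 (KOH, EtOH, rt) gives (E)-1-(2-hydroxy-3,4,5-trimethoxyphenyl)-3-[3,4-dimethoxy-5-(methoxymethoxy)phenyl]prop-2-en-1-one F4. Cleavage of the acetal with HCl in MeOH at 40 °C returns 6; any flavanone 7 formed under the acid is on the pathway of step 3 and does no harm.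

Step 3. Risk: electrophilic iodine may iodinate or oxidise the free, electron-rich ring-B phenol, or the dehydrogenation may stop at the flavanone. The fallback sets out from 6 and comes back at 8, separating cyclisation from dehydrogenation and using a quinone oxidant on a masked phenol. Chalcone 6 is isomerised with sodium acetate in refluxing EtOH to flavanone 7, which is now isolated. Acetylation (Ac2O, pyridine, rt) gives 5-(6,7,8-trimethoxy-4-oxochroman-2-yl)-2,3-dimethoxyphenyl acetate F5. Dehydrogenation with DDQ in refluxing dioxane gives 5-(6,7,8-trimethoxy-4-oxo-4H-chromen-2-yl)-2,3-dimethoxyphenyl acetate F6. Removal of the acetate with K2CO3 in MeOH at rt gives 8.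

**Further compounds**
F1 | step 1 | 2-hydroxy-3,4,5-trimethoxybenzaldehyde | COc1cc(C=O)c(O)c(OC)c1OC
F2 | step 1 | 1-(2-hydroxy-3,4,5-trimethoxyphenyl)ethanol (racemic) | CC(O)c1cc(OC)c(OC)c(OC)c1O
F3 | step 2 | 3,4-dimethoxy-5-(methoxymethoxy)benzaldehyde | COCOc1cc(C=O)cc(OC)c1OC
F4 | step 2 | (E)-1-(2-hydroxy-3,4,5-trimethoxyphenyl)-3-[3,4-dimethoxy-5-(methoxymethoxy)phenyl]prop-2-en-1-one | COCOc1cc(/C=C/C(=O)c2cc(OC)c(OC)c(OC)c2O)cc(OC)c1OC
F5 | step 3 | 5-(6,7,8-trimethoxy-4-oxochroman-2-yl)-2,3-dimethoxyphenyl acetate (racemic) | CC(=O)Oc1cc(C2CC(=O)c3cc(OC)c(OC)c(OC)c3O2)cc(OC)c1OC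
F6 | step 3 | 5-(6,7,8-trimethoxy-4-oxo-4H-chromen-2-yl)-2,3-dimethoxyphenyl acetate | CC(=O)Oc1cc(-c2cc(=O)c3cc(OC)c(OC)c(OC)c3o2)cc(OC)c1OC
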